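**Retrosynthetic overview**
1. Kanzonol I is a (3R)-isoflavan. Its pyran ring D is fused to two neighbouring ring-B carbons, through its oxygen at C2' and through C4'' at C3', in the gap between C1' (bonded to C3 of ring C) and the free 4'-OH. A C2'–C3' aryne activates exactly these two atoms.
2. After removal of a 4'-O-MOM group, ring D is cut at C2'–O, C3'–C4'' and O–C2''. This gives 3-methylbut-2-enal and an isoflavan with 2'-OTf, 3'-SiMe3 and 4'-OMOM on ring B.
3. The triflate goes back to a 2'-O-diethylcarbamate, the group that earlier directed the silylation. Ring C is cut at O1–C2 (Mitsunobu etherification) and at C3–C4 (oxazolidinone-controlled benzylation, which sets C3).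
4. The ring-B arylacetyl imide comes from 4-bromoresorcinol. The ring-A benzylic bromide comes from 3,5-dimethoxyphenol and prenyl bromide, with its phenol masked as an electron-poor tosylate to tame the bromide.
5. Ring order: A and B are bought, ring C is closed in step 17, ring D in step 20.

Key step: step 20

Remark: isoflavan numbering is used for all compounds that hold both aryl rings; the SMILES encodes 3R, which in the chelated-enolate alkylation model calls for the (R)-4-benzyl auxiliary; LiN(i-Pr)2, NaN(SiMe3)2 and BrZnCH2CO2Et are taken as purchased solutions.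

**Step 1**
Reactants: 1 4-bromoresorcinol
Product: 2 2-bromo-5-(methoxymethoxy)phenol
Conditions: MOMCl (1.0 equiv), K2CO3, acetone, 0 °C to rt
Reagents that add atoms: chloromethyl methyl ether (MOMCl), COCCl
Why: Williamson-type O-alkylation in which the OH para to bromine, being unhindered and the conjugate acid of the more nucleophilic phenoxide, should react ahead of the OH flanked and inductively deactivated by the ortho bromine, with minor isomers removed by chromatography.

**Step 2**
Reactants: 2 2-bromo-5-(methoxymethoxy)phenol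
Product: 3 2-bromo-5-(methoxymethoxy)phenyl N,N-diethylcarbamate
Conditions: Et2NCOCl, K2CO3, MeCN, reflux
Reagents that add atoms: N,N-diethylcarbamoyl chloride, CCN(CC)C(=O)Cl
Why: O-carbamoylation of the remaining phenol puts a base-stable directing group on the future O2' that also masks this oxygen through the later enolate and hydride steps.

**Step 3**
Reactants: 3 2-bromo-5-(methoxymethoxy)phenyl N,N-diethylcarbamate
Product: 5 6-bromo-3-(methoxymethoxy)-2-(trimethylsilyl)phenyl N,N-diethylcarbamate, via aryllithium 4 (not isolated)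
Conditions: Me3SiCl (3 equiv) present, LiN(i-Pr)2 (1.15 equiv) added, THF, −78 °C
Reagents that add atoms: chlorotrimethylsilane, C[Si](C)(C)Cl
Why: Directed ortho-metalation with in situ quench, in which the C–H between carbamate and OMOM is the most acidic site by cooperative 1,3-direction, the amide base does not exchange the bromide as an alkyllithium would, and the Me3SiCl already present traps aryllithium 4 before anionic Fries rearrangement or halogen migration can start.

**Step 4**
Reactants: 5 6-bromo-3-(methoxymethoxy)-2-(trimethylsilyl)phenyl N,N-diethylcarbamate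
Product: 6 ethyl 2-[2-(diethylcarbamoyloxy)-4-(methoxymethoxy)-3-(trimethylsilyl)phenyl]acetate
Conditions: BrZnCH2CO2Et (1.8 equiv), Pd2(dba)3 (cat.), XPhos (cat.), THF, 65 °C
Reagents that add atoms: (2-ethoxy-2-oxoethyl)zinc bromide, CCOC(=O)C[Zn]Br
Why: Negishi-type cross-coupling of a Reformatsky reagent under zerovalent palladium catalysis replaces Br by CH2CO2Et in a nearly neutral medium that leaves carbamate, acetal and aryl silane alone.

**Step 5**
Reactants: 6 ethyl 2-[2-(diethylcarbamoyloxy)-4-(methoxymethoxy)-3-(trimethylsilyl)phenyl]acetate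
Product: 7 2-[2-(diethylcarbamoyloxy)-4-(methoxymethoxy)-3-(trimethylsilyl)phenyl]acetic acid
Conditions: LiOH, THF/MeOH/H2O, rt; then cold 0.5 M HCl to pH 4
Reagents that add atoms: lithium hydroxide, [Li+].[OH-]
Why: Saponification of the unhindered ethyl ester is much faster than attack on the flanked diethylcarbamate, and brief cold acidification to pH 4 spares the MOM ether and the acid-labile C–Si bond.

**Step 6**
Reactants: 7 2-[2-(diethylcarbamoyloxy)-4-(methoxymethoxy)-3-(trimethylsilyl)phenyl]acetic acid; 8 (R)-4-benzyl-1,3-oxazolidin-2-one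
Product: 10 (R)-4-benzyl-3-{2-[2-(diethylcarbamoyloxy)-4-(methoxymethoxy)-3-(trimethylsilyl)phenyl]acetyl}-1,3-oxazolidin-2-one, via mixed pivalic anhydride 9 (not isolated)
Conditions: PivCl, Et3N, THF, −20 °C; then LiCl, 8, −20 °C to rt
Reagents that add atoms: none
Why: Mixed-anhydride N-acylation of the oxazolidinone under LiCl/Et3N activation needs no strong base and attaches the auxiliary without touching its stereocentre.

**Step 7**
Reactants: 11 3,5-dimethoxyphenol
Product: 12 (3,5-dimethoxyphenoxy)triisopropylsilane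
Conditions: TIPSCl, imidazole, DMF, rt
Reagents that add atoms: chlorotriisopropylsilane, CC(C)[Si](Cl)(C(C)C)C(C)C
Why: O-silylation with a bulky group turns the phenol into a non-directing substituent that shields its own ortho positions in the next lithiation.

**Step 8**
Reactants: 12 (3,5-dimethoxyphenoxy)triisopropylsilane; 13 prenyl bromide
Product: 15 [3,5-dimethoxy-4-(3-methylbut-2-en-1-yl)phenoxy]triisopropylsilane, via aryllithium 14 (not isolated)
Conditions: n-BuLi, THF, 0 °C to rt; then 13, −78 °C to rt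
Reagents that add atoms: none
Why: Directed ortho-lithiation should occur at C4 between the two methoxy groups because OTIPS neither binds lithium well nor leaves room beside it, and SN2 alkylation of aryllithium 14 at the primary carbon of 13 gives the linear prenyl arene.

**Step 9**
Reactants: 15 [3,5-dimethoxy-4-(3-methylbut-2-en-1-yl)phenoxy]triisopropylsilane
Product: 16 3,5-dimethoxy-4-(3-methylbut-2-en-1-yl)phenol
Conditions: Bu4NF, THF, 0 °C
Reagents that add atoms: none
Why: Fluoride-induced Si–O cleavage frees a mirror-symmetric phenol whose two ortho positions are equivalent.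

**Step 10**
Reactants: 16 3,5-dimethoxy-4-(3-methylbut-2-en-1-yl)phenol
Product: 17 6-hydroxy-2,4-dimethoxy-3-(3-methylbut-2-en-1-yl)benzaldehyde
Conditions: MgCl2, Et3N, (CH2O)n, MeCN, reflux; dilute HCl work-up
Reagents that add atoms: paraformaldehyde (as formaldehyde), C=O
Why: MgCl2-mediated ortho-formylation (Casnati–Skattebøl reaction) delivers formaldehyde within the magnesium phenoxide chelate so that only an ortho carbon reacts, symmetry allows a single product, and the non-acidic medium leaves the prenyl group intact.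

**Step 11**
Reactants: 17 6-hydroxy-2,4-dimethoxy-3-(3-methylbut-2-en-1-yl)benzaldehyde
Product: 18 2-formyl-3,5-dimethoxy-4-(3-methylbut-2-en-1-yl)phenyl 4-methylbenzenesulfonate
Conditions: TsCl, Et3N, DMAP (cat.), CH2Cl2, 0 °C to rt
Reagents that add atoms: 4-toluenesulfonyl chloride, Cc1ccc(S(=O)(=O)Cl)cc1
Why: O-sulfonylation masks the phenol with an electron-withdrawing group, so that the benzylic halide made from it has only two donor oxygens and ionises far less readily than a 2,4,6-trialkoxybenzyl halide.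

**Step 12**
Reactants: 18 2-formyl-3,5-dimethoxy-4-(3-methylbut-2-en-1-yl)phenyl 4-methylbenzenesulfonate
Product: 19 2-(hydroxymethyl)-3,5-dimethoxy-4-(3-methylbut-2-en-1-yl)phenyl 4-methylbenzenesulfonate
Conditions: NaBH4, MeOH/THF, 0 °C
Reagents that add atoms: none
Why: Chemoselective borohydride reduction of the aldehyde, in which sulfonate and alkene are inert and the sulfonyl group, unlike an acyl group, does not migrate to the new alkoxide.

**Step 13**
Reactants: 19 2-(hydroxymethyl)-3,5-dimethoxy-4-(3-methylbut-2-en-1-yl)phenyl 4-methylbenzenesulfonate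
Product: 20 2-(bromomethyl)-3,5-dimethoxy-4-(3-methylbut-2-en-1-yl)phenyl 4-methylbenzenesulfonate
Conditions: CBr4, PPh3 (added last), CH2Cl2, −20 to 0 °C; short silica pad, used at once
Reagents that add atoms: tetrabromomethane, BrC(Br)(Br)Br
Why: The Appel bromination runs under neutral conditions without HBr, so the trisubstituted alkene is not hydrobrominated and the sensitive bromide is not exposed to acid.

**Step 14**
Reactants: 10 (R)-4-benzyl-3-{2-[2-(diethylcarbamoyloxy)-4-(methoxymethoxy)-3-(trimethylsilyl)phenyl]acetyl}-1,3-oxazolidin-2-one; 20 2-(bromomethyl)-3,5-dimethoxy-4-(3-methylbut-2-en-1-yl)phenyl 4-methylbenzenesulfonate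
Product: 22 (R)-4-benzyl-3-{(2R)-2-[2-(diethylcarbamoyloxy)-4-(methoxymethoxy)-3-(trimethylsilyl)phenyl]-3-[2,4-dimethoxy-3-(3-methylbut-2-en-1-yl)-6-(tosyloxy)phenyl]propanoyl}-1,3-oxazolidin-2-one, via sodium Z-enolate 21 (not isolated)
Conditions: NaN(SiMe3)2 (1.05 equiv), THF, −78 °C; then 20 (1.3 equiv), −78 to −30 °C
Reagents that add atoms: none
Why: Evans asymmetric alkylation, in which the chelated sodium Z-enolate 21 is shielded on one face by the benzyl group of the (R)-auxiliary, so the SN2 attack on 20 comes from the open face and sets the future C3 as R.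

**Step 15**
Reactants: 22 the alkylated imide of step 14
Product: 23 (2R)-2-[2-(diethylcarbamoyloxy)-4-(methoxymethoxy)-3-(trimethylsilyl)phenyl]-3-[2,4-dimethoxy-3-(3-methylbut-2-en-1-yl)-6-(tosyloxy)phenyl]propan-1-ol
Conditions: LiBH4, MeOH (2 equiv), Et2O/THF, 0 °C
Reagents that add atoms: none
Why: Reductive removal of the auxiliary, in which LiBH4 attacks the exocyclic imide carbonyl, does not enolise the α-aryl centre at 0 °C, and leaves diethylcarbamate and aryl sulfonate untouched.

**Step 16**
Reactants: 23 the tosyloxy alcohol of step 15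
Product: 24 (2R)-2-[2-(diethylcarbamoyloxy)-4-(methoxymethoxy)-3-(trimethylsilyl)phenyl]-3-[6-hydroxy-2,4-dimethoxy-3-(3-methylbut-2-en-1-yl)phenyl]propan-1-ol
Conditions: Mg turnings, MeOH/THF, rt
Reagents that add atoms: none
Why: Single-electron reductive cleavage of the aryl sulfonate S–O bond by Mg in MeOH frees the ring-A phenol without acid, fluoride or hot hydroxide, which would endanger the MOM ether, the C–Si bond and the carbamate respectively.

**Step 17**
Reactants: 24 the phenol alcohol of step 16
Product: 25 (3R)-5,7-dimethoxy-4'-(methoxymethoxy)-6-(3-methylbut-2-en-1-yl)-3'-(trimethylsilyl)isoflavan-2'-yl N,N-diethylcarbamate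
Conditions: PPh3, DIAD, THF, 0 °C to rt
Reagents that add atoms: none
Why: Intramolecular Mitsunobu etherification, in which the primary alcohol is activated and displaced by the only free phenol in a 6-exo-tet closure of ring C at C2, so C3 is not involved.

**Step 18**
Reactants: 25 the isoflavan carbamate of step 17
Product: 26 (3R)-2'-hydroxy-5,7-dimethoxy-4'-(methoxymethoxy)-6-(3-methylbut-2-en-1-yl)-3'-(trimethylsilyl)isoflavan
Conditions: LiAlH4, THF, 0 °C to reflux; aqueous NaOH work-up
Reagents that add atoms: none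
Why: Hydride reduction of the aryl carbamate carbonyl expels the phenoxide, while ethers, acetal, isolated alkene and aryl silane are inert to LiAlH4.

**Step 19**
Reactants: 26 the 2'-phenol of step 18
Product: 27 (3R)-5,7-dimethoxy-4'-(methoxymethoxy)-6-(3-methylbut-2-en-1-yl)-3'-(trimethylsilyl)isoflavan-2'-yl trifluoromethanesulfonate
Conditions: Tf2O, pyridine, CH2Cl2, −20 to 0 °C
Reagents that add atoms: trifluoromethanesulfonic anhydride, O=S(=O)(OS(=O)(=O)C(F)(F)F)C(F)(F)F
Why: O-triflation of the ortho-silyl phenol completes the fluoride-triggered aryne precursor, and pyridine buffers the medium so that the MOM acetal and the C–Si bond survive.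

**Step 20**
Reactants: 27 the ring-B silyl triflate of step 19; 28 3-methylbut-2-enal
Product: 32 4'-O-MOM Kanzonol I, via aryne 29 (not isolated), via benzoxete 30 (not isolated), via ortho-quinone methide 31 (not isolated)
Conditions: CsF (4 equiv), 28 (10 equiv), MeCN, 25 to 45 °C, 27 added slowly
Reagents that add atoms: none
Why: Fluoride attack on the 3'-SiMe3 group with loss of the 2'-triflate unmasks the C2'–C3' aryne 29; the carbonyl oxygen of 28 adds to C2', the C3' aryl anion collapses on the activated carbonyl carbon (stepwise formal [2+2], four-membered closure) to benzoxete 30, and strain-driven 4π ring opening gives ortho-quinone methide 31. Ring D is then closed by a thermal oxa-6π electrocyclisation of the 1-oxatriene O=C2'–C3'=C4''–C3''=C2'', which forms O–C2'' and restores the aromaticity of ring B. The closest known reaction type is the fluoride-induced annulation of ortho-silylaryl triflates with α,β-unsaturated aldehydes to 2H-chromenes, and its last event is the electrocyclisation that also operates in phenol–enal chromene syntheses. No stereocentre is created (C2'' carries two methyl groups and the benzoxete carbon becomes sp2 again), and C3 lies outside all bond changes, so its R configuration is kept. The step needs O-attack at C2': the σ-withdrawing 4'-OMOM group next to C3' distorts the aryne so that C2' is the more linear, more electrophilic carbon and the developing negative charge sits at C3' beside oxygen, which should outweigh the steric demand of the C1' substituent. Excess 28 and slow release of the aryne keep bimolecular capture ahead of an ene reaction with the prenyl group and of capture of 31 by a second aryne.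

**Step 21**
Reactants: 32 4'-O-MOM Kanzonol I
Product: 33 Kanzonol I
Conditions: p-TsOH·H2O (cat.), MeOH, 40 °C
Reagents that add atoms: none
Why: Acid-catalysed transacetalisation to methanol removes the phenolic MOM group under conditions mild enough to leave the prenyl alkene and the 2,2-dimethylchromene unprotonated, and C3 has no pathway for epimerisation.

**Compound list**
1 | 4-bromoresorcinol | Oc1ccc(Br)c(O)c1 | starting material
2 | 2-bromo-5-(methoxymethoxy)phenol | COCOc1ccc(Br)c(O)c1 | intermediate
3 | 2-bromo-5-(methoxymethoxy)phenyl N,N-diethylcarbamate | CCN(CC)C(=O)Oc1cc(OCOC)ccc1Br | intermediate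
4 | [3-bromo-2-(diethylcarbamoyloxy)-6-(methoxymethoxy)phenyl]lithium | CCN(CC)C(=O)Oc1c([Li])c(OCOC)ccc1Br | intermediate
5 | 6-bromo-3-(methoxymethoxy)-2-(trimethylsilyl)phenyl N,N-diethylcarbamate | CCN(CC)C(=O)Oc1c(Br)ccc(OCOC)c1[Si](C)(C)C | intermediate
6 | ethyl 2-[2-(diethylcarbamoyloxy)-4-(methoxymethoxy)-3-(trimethylsilyl)phenyl]acetate | CCOC(=O)Cc1ccc(OCOC)c([Si](C)(C)C)c1OC(=O)N(CC)CC | intermediate
7 | 2-[2-(diethylcarbamoyloxy)-4-(methoxymethoxy)-3-(trimethylsilyl)phenyl]acetic acid | OC(=O)Cc1ccc(OCOC)c([Si](C)(C)C)c1OC(=O)N(CC)CC | intermediate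
8 | (R)-4-benzyl-1,3-oxazolidin-2-one | O=C1N[C@H](Cc2ccccc2)CO1 | starting material
9 | mixed anhydride of 7 and pivalic acid | CC(C)(C)C(=O)OC(=O)Cc1ccc(OCOC)c([Si](C)(C)C)c1OC(=O)N(CC)CC | intermediate
10 | (R)-4-benzyl-3-(ring-B arylacetyl)-1,3-oxazolidin-2-one | O=C(Cc1ccc(OCOC)c([Si](C)(C)C)c1OC(=O)N(CC)CC)N1C(=O)OC[C@H]1Cc1ccccc1 | intermediate
11 | 3,5-dimethoxyphenol | COc1cc(O)cc(OC)c1 | starting material
12 | (3,5-dimethoxyphenoxy)triisopropylsilane | COc1cc(OC)cc(O[Si](C(C)C)(C(C)C)C(C)C)c1 | intermediate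
13 | prenyl bromide (1-bromo-3-methylbut-2-ene) | CC(C)=CCBr | starting material
14 | [2,6-dimethoxy-4-(triisopropylsilyloxy)phenyl]lithium | COc1cc(O[Si](C(C)C)(C(C)C)C(C)C)cc(OC)c1[Li] | intermediate
15 | [3,5-dimethoxy-4-(3-methylbut-2-en-1-yl)phenoxy]triisopropylsilane | COc1cc(O[Si](C(C)C)(C(C)C)C(C)C)cc(OC)c1CC=C(C)C | intermediate
16 | 3,5-dimethoxy-4-(3-methylbut-2-en-1-yl)phenol | COc1cc(O)cc(OC)c1CC=C(C)C | intermediate
17 | 6-hydroxy-2,4-dimethoxy-3-(3-methylbut-2-en-1-yl)benzaldehyde | COc1cc(O)c(C=O)c(OC)c1CC=C(C)C | intermediate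
18 | 2-formyl-3,5-dimethoxy-4-(3-methylbut-2-en-1-yl)phenyl tosylate | COc1cc(OS(=O)(=O)c2ccc(C)cc2)c(C=O)c(OC)c1CC=C(C)C | intermediate
19 | 2-(hydroxymethyl)-3,5-dimethoxy-4-(3-methylbut-2-en-1-yl)phenyl tosylate | COc1cc(OS(=O)(=O)c2ccc(C)cc2)c(CO)c(OC)c1CC=C(C)C | intermediate
20 | 2-(bromomethyl)-3,5-dimethoxy-4-(3-methylbut-2-en-1-yl)phenyl tosylate | COc1cc(OS(=O)(=O)c2ccc(C)cc2)c(CBr)c(OC)c1CC=C(C)C | intermediate
21 | sodium Z-enolate of imide 10 | [Na+].[O-]/C(=C\c1ccc(OCOC)c([Si](C)(C)C)c1OC(=O)N(CC)CC)N1C(=O)OC[C@H]1Cc1ccccc1 | intermediate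
22 | (2R)-benzylated imide carrying the (R)-auxiliary | O=C(N1C(=O)OC[C@H]1Cc1ccccc1)[C@@H](c1ccc(OCOC)c([Si](C)(C)C)c1OC(=O)N(CC)CC)Cc1c(OS(=O)(=O)c2ccc(C)cc2)cc(OC)c(CC=C(C)C)c1OC | intermediate
23 | (2R)-2-(ring-B aryl)-3-(ring-A aryl, 6-OTs)propan-1-ol | OC[C@@H](c1ccc(OCOC)c([Si](C)(C)C)c1OC(=O)N(CC)CC)Cc1c(OS(=O)(=O)c2ccc(C)cc2)cc(OC)c(CC=C(C)C)c1OC | intermediate
24 | (2R)-2-(ring-B aryl)-3-(ring-A aryl, 6-OH)propan-1-ol | OC[C@@H](c1ccc(OCOC)c([Si](C)(C)C)c1OC(=O)N(CC)CC)Cc1c(O)cc(OC)c(CC=C(C)C)c1OC | intermediate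
25 | (3R)-isoflavan with 2'-OC(O)NEt2, 3'-SiMe3, 4'-OMOM | COc1cc2c(c(OC)c1CC=C(C)C)C[C@H](c1ccc(OCOC)c([Si](C)(C)C)c1OC(=O)N(CC)CC)CO2 | intermediate
26 | (3R)-isoflavan with 2'-OH, 3'-SiMe3, 4'-OMOM | COc1cc2c(c(OC)c1CC=C(C)C)C[C@H](c1ccc(OCOC)c([Si](C)(C)C)c1O)CO2 | intermediate
27 | (3R)-isoflavan with 2'-OTf, 3'-SiMe3, 4'-OMOM | COc1cc2c(c(OC)c1CC=C(C)C)C[C@H](c1ccc(OCOC)c([Si](C)(C)C)c1OS(=O)(=O)C(F)(F)F)CO2 | intermediate
28 | 3-methylbut-2-enal | CC(C)=CC=O | starting material
29 | (3R)-isoflavan C2'–C3' aryne, 4'-OMOM | COc1cc2c(c(OC)c1CC=C(C)C)C[C@H](C1=CC=C(OCOC)C#C1)CO2 | intermediate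
30 | benzoxete (O on C2', CH(CH=CMe2) on C3', new carbon unassigned) | COc1cc2c(c(OC)c1CC=C(C)C)C[C@H](c1ccc(OCOC)c3c1OC3C=C(C)C)CO2 | intermediate
31 | ortho-quinone methide (C2'=O, Z-configured C3'=C4''H–CH=CMe2) | COc1cc2c(c(OC)c1CC=C(C)C)C[C@H](C1=CC=C(OCOC)/C(=C/C=C(C)C)C1=O)CO2 | intermediate
32 | 4'-O-MOM Kanzonol I | COc1cc2c(c(OC)c1CC=C(C)C)C[C@H](c1ccc(OCOC)c3c1OC(C)(C)C=C3)CO2 | intermediate
33 | Kanzonol I, (3R) | COc1cc2c(c(OC)c1CC=C(C)C)C[C@H](c1ccc(O)c3c1OC(C)(C)C=C3)CO2 | target

**Totals**
Total step count: 21.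
Longest linear sequence: 15 steps (steps 7–21, from 3,5-dimethoxyphenol). The ring-B branch contributes 14 (steps 1–6 and 14–21).

**Steps most likely to fail**

**1. Step 20.**
- What may go wrong: O-attack may drift to C3' under the steric pressure of the C1' substituent. The aryne may be consumed by an ene reaction with the prenyl chain, by fluoride, or by the ring-C oxygen. The enal may self-condense under basic fluoride.
- Fallback: build the same ring D from the phenol by a sigmatropic route, setting out from 26.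
- Bu4NF in wet THF at 50 °C removes the silyl group to give (3R)-2'-hydroxy-5,7-dimethoxy-4'-(methoxymethoxy)-6-prenylisoflavan F1.
- O-alkylation with 3-chloro-3-methylbut-1-yne (DBU, CuCl2 cat., MeCN, 0 °C) gives its 1,1-dimethylpropargyl ether F2.
- Heating in N,N-diethylaniline at about 150 °C brings about aromatic Claisen rearrangement to C3', the only free ortho carbon, then a 1,5-hydrogen shift and oxa-6π closure. The sequence comes back to the route at 32.

**2. Step 14.**
- What may go wrong: the bromide may ionise and self-alkylate before it meets the enolate. SN2 attack at the doubly ortho-substituted benzylic carbon may be slow. On warming, the carbamoyl group may move from O2' to the enolate carbon.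
- Fallback: set the same centre by an aldol addition to the stable aldehyde, setting out from 7 and 18.
- Acid 7 is coupled as in step 6 with (S)-4-benzyl-1,3-oxazolidin-2-one to give the (S)-auxiliary imide F3.
- Its dibutylboron Z-enolate (Bu2BOTf, Et3N, CH2Cl2, −78 to 0 °C, buffered H2O2 work-up) adds to 18 through a closed chair transition state to give the (2S,3S)-syn-aldol F4. Boron aldol addition and chelate alkylation use opposite enolate faces, hence the change of auxiliary.
- 1,1'-Thiocarbonyldiimidazole converts the benzylic alcohol into the imidazolyl thiocarbamate F5.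
- Bu3SnH/AIBN in toluene at 80 °C (Barton–McCombie deoxygenation) gives the (2R)-imide with the (S)-auxiliary F6.
- LiBH4 as in step 15 brings the sequence back to the route at 23.

**3. Step 1.**
- What may go wrong: discrimination between the two phenols may be poor, with double alkylation alongside, because the hindered OH is also the more acidic one.
- Fallback: a steric relay, setting out from 1.
- TIPSCl (1.0 equiv) and imidazole in CH2Cl2 at 0 °C silylate the open OH to give 2-bromo-5-(triisopropylsilyloxy)phenol F7.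
- Et2NCOCl, Et3N and DMAP give the silyloxy carbamate F8.
- Bu4NF at 0 °C gives 2-bromo-5-hydroxyphenyl N,N-diethylcarbamate F9.
- MOMCl with i-Pr2NEt brings the sequence back to the route at 3.

**Further compounds**
F1 | step 20 | (3R)-2'-hydroxy-5,7-dimethoxy-4'-(methoxymethoxy)-6-prenylisoflavan | COc1cc2c(c(OC)c1CC=C(C)C)C[C@H](c1ccc(OCOC)cc1O)CO2
F2 | step 20 | 2'-O-(2-methylbut-3-yn-2-yl) ether of F1 | COc1cc2c(c(OC)c1CC=C(C)C)C[C@H](c1ccc(OCOC)cc1OC(C)(C)C#C)CO2
F3 | step 14 | (S)-4-benzyl-3-(ring-B arylacetyl)-1,3-oxazolidin-2-one | O=C(Cc1ccc(OCOC)c([Si](C)(C)C)c1OC(=O)N(CC)CC)N1C(=O)OC[C@@H]1Cc1ccccc1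
F4 | step 14 | (2S,3S)-syn-aldol of F3 and 18 | O=C(N1C(=O)OC[C@@H]1Cc1ccccc1)[C@@H](c1ccc(OCOC)c([Si](C)(C)C)c1OC(=O)N(CC)CC)[C@H](O)c1c(OS(=O)(=O)c2ccc(C)cc2)cc(OC)c(CC=C(C)C)c1OC
F5 | step 14 | O-(imidazol-1-ylthiocarbonyl) derivative of F4 | O=C(N1C(=O)OC[C@@H]1Cc1ccccc1)[C@@H](c1ccc(OCOC)c([Si](C)(C)C)c1OC(=O)N(CC)CC)[C@H](OC(=S)n1ccnc1)c1c(OS(=O)(=O)c2ccc(C)cc2)cc(OC)c(CC=C(C)C)c1OC
F6 | step 14 | (2R)-benzylated imide carrying the (S)-auxiliary | O=C(N1C(=O)OC[C@@H]1Cc1ccccc1)[C@@H](c1ccc(OCOC)c([Si](C)(C)C)c1OC(=O)N(CC)CC)Cc1c(OS(=O)(=O)c2ccc(C)cc2)cc(OC)c(CC=C(C)C)c1OC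
F7 | step 1 | 2-bromo-5-(triisopropylsilyloxy)phenol | CC(C)[Si](Oc1ccc(Br)c(O)c1)(C(C)C)C(C)C
F8 | step 1 | 2-bromo-5-(triisopropylsilyloxy)phenyl N,N-diethylcarbamate | CCN(CC)C(=O)Oc1cc(O[Si](C(C)C)(C(C)C)C(C)C)ccc1Br
F9 | step 1 | 2-bromo-5-hydroxyphenyl N,N-diethylcarbamate | CCN(CC)C(=O)Oc1cc(O)ccc1Br
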